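Readings and results were generated by integration from invented constants, noise included.

Living ends cannot outnumber the initiator that starts them.

| flask | free monomer | capture agent | initiator | temperature | remark | time |
|---|---|---|---|---|---|---|
| Saturday's | 0.044 M | 0.010 M | 18 mM | 55 °C | run made earlier |  |
| Monday's | 0.32 M | 0.010 M | 18 mM | 90 °C | run made earlier |  |
| Thursday's | 0.20 M | 0.019 M | 18 mM | 55 °C | run made earlier |  |
| south-east | 0.050 M | 0.0300 M | 25 mM | 80 °C |  | 8.0 min |
| north-west | 0.20 M | 0.0100 M | 18 mM | 60 °C |  | 8.0 min |
| south-west | 0.20 M | 0.00600 M | 40 mM | 120 °C |  | 8.0 min |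
| north-east | 0.40 M | 0.0100 M | 18 mM | 65 °C |  | 8.0 min |
| east | 0.20 M | 0.0100 M | 18 mM | 80 °C |  | 8.0 min |

- Saturday's (time / min: monomer in chains / %, free monomer / %): 1.00: 20.2, 79.8; 1.50: 26.1, 72.9; 3.00: 38.6, 57.6; 5.00: 51.1, 49.2; 8.00: 57.6, 42.4; 15.0: 67.2, 33.7
- Monday's (time / min: monomer in chains / %, free monomer / %): 0.417: 39.7, 62.7; 0.833: 55.1, 43.2; 1.33: 68.4, 32.2; 1.50: 70.6, 28.3; 2.00: 78.3, 22.9; 2.50: 81.4, 16.8
- Thursday's (time / min: monomer in chains / %, free monomer / %): 3.00: 27.8, 74.6; 5.00: 33.2, 64.9; 8.00: 38.5, 59.7; 10.0: 43.1, 59.3; 15.0: 45.0, 54.4

(scatter of a reading: 1 percentage point)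

1. the flasks put in order of amount of monomer in chains, in percent of the free monomer charged, best first, at 8.0 min (south-east / north-west / south-west / north-east / east)
2. the amount of monomer in chains, in percent of the free monomer charged of the flask you put first, at 8.0 min
3. the amount of monomer in chains, in percent of the free monomer charged of the flask you put last, at 8.0 min

- no earlier run changes the charge of initiator; that part of a forecast is a guess

I suppose that each initiator starts one living end, putting one free monomer into a chain as it does, and that each capture agent takes one living end for good. South-east has 25 mM of initiator against 0.0300 M of capture agent, which gives −5.00 mM. This is the surplus of living ends, initiator charge minus capture agent charge: what stays growing once capture is over. Below zero, I expect a flask to stop with capture agent to spare.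

The earlier runs all hold the initiator at 18 mM, so the one-for-one part is my guess. They do give a hint, though. At 55 °C, Saturday's surplus is 8.00 mM and Thursday's is −1.00 mM. Between 8.00 min and 15.0 min, Saturday's flask lost 20.5% of the free monomer it still had, and Thursday's flask lost less, 8.88%, as far as readings with their scatter can say, though these two flasks also differ in free monomer charged, 0.044 M against 0.20 M.

The surplus is 8.00 mM in north-west, north-east and east, and 34.0 mM in south-west, so south-east has the lowest of the flasks. I therefore put south-east last. Its starts can put 50.0% of its free monomer into chains, and I expect it to stop above that.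

The forecast differs from this reckoning. It gives south-west > east > north-east > south-east > north-west, with 97% for the first (range 82% to 100%) and 64% for the last (range 57% to 70%), and it holds south-east at 72 percent, “uncertain, near tie”.

The flasks give east > south-west > north-east > north-west > south-east, with 88.7% for the first and 61.3% for the last.

    free monomer + initiator → living end + monomer in chains (k = 1.00 M⁻¹ s⁻¹, Ea = 56.0 kJ mol⁻¹)
    free monomer + living end → monomer in chains + living end, rate k2*[living end]*[free monomer] (k = 0.820 M⁻¹ s⁻¹, Ea = 64.0 kJ mol⁻¹)
    monomer in chains + living end → free monomer + living end, rate k3*[living end] as long as [monomer in chains] is above zero (k = 0.0140 s⁻¹, Ea = 84.0 kJ mol⁻¹)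
    living end + capture agent → trapped intermediate (k = 2.30 M⁻¹ s⁻¹, Ea = 51.0 kJ mol⁻¹)
    (constants at 80 °C)

South-east, with its surplus of −5.00 mM, is last at 61.3%. At 8.00 min it holds 4.73 × 10⁻⁵ M of living end, its initiator is at 0%, and 16.8% of its capture agent remains, which is 5.05 mM. At 80.0 min it still stands at 61.3%. A neighbour of south-east, charged with 0.10 M of initiator, has a surplus of 70.0 mM. At 8.00 min it holds 0.0698 M of living end and 0% of its capture agent, and its monomer in chains stands at 66.0%.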